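**Retrosynthetic overview**
1. Target 24 ⇐ diol 22 (acetate at C13–O, methacrylate at C8–O) ⇐ bis-silyl ether 21, which already holds the 10-membered carbocycle, the cis-epoxide, the butenolide and the exocyclic-methylene ketone.
2. 21 ⇐ 19 by a Pd-catalysed decarboxylative ring contraction: the 12-membered lactone ring of 19 (C1–C8, the carboxyl carbon on C8, its ester O, C14, C10) loses CO2 and re-closes through a new C8–C9 bond as the 10-membered carbocycle C1–C10.
3. Enabling feature: in 19 the lactone O–CH2 (C14) is allylic to the exocyclic C10=CH2 conjugated with the C1 ketone (a 2-acylallyl ester with two equivalent CH2 termini), and the lactone carboxyl sits on C8, which is α-oxygenated and vinylogous to the butenolide C12=O through C7=C11; ionisation plus CO2 loss therefore gives a stabilised dienolate tethered to the allyl cation.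
4. 19 ⇐ aldehyde 16 by intramolecular Nozaki–Hiyama–Kishi coupling/lactonisation (C6–C7 bond; butenolide and 12-membered ring in one operation), then oxidation at C1; 16 ⇐ ester of diol 6 with acid 13.
5. 6 from nerol (Sharpless epoxidation sets C4/C5, ozonolysis, NHK with 2-bromoallyl alcohol); 13 from tert-butyl glyoxylate, methyl propiolate and formaldehyde. Ring order: oxirane (step 1) → 12-membered lactone + butenolide (step 12) → 10-membered carbocycle (step 14).

Key step: step 14

Remark on the chemistry: germacrane numbering is used (C1 ketone, C4/C5 epoxide with CH3 on C4, C6 lactone O–CH, C7=C11, C8 O-acyl carbon, C10=C14H2, C12 lactone C=O, C13 CH2O); C1 and C8 are carried as epimer mixtures because both centres are erased later (C1 in step 13, C8 in step 14).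

**Route**

Step 1
Reactants: 1 nerol
Product: 2 (2R,3S)-2,3-epoxynerol
Conditions: Ti(OiPr)4 (cat.), D-(−)-diethyl tartrate (cat.), t-BuOOH, 4 Å MS, CH2Cl2, −20 °C
Reagents that add atoms: tert-butyl hydroperoxide CC(C)(C)OO
Why: Sharpless asymmetric epoxidation of the (Z)-allylic alcohol, in which the D-(−)-tartrate/Ti complex selects the alkene face that gives the (2R,3S) cis-epoxide (C4 S, C5 R of the target) and leaves the remote trisubstituted alkene untouched.

Step 2
Reactants: 2 (2R,3S)-2,3-epoxynerol
Product: 3 triethylsilyl ether of 2
Conditions: Et3SiCl, imidazole, CH2Cl2, 0 °C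
Reagents that add atoms: chlorotriethylsilane CC[Si](Cl)(CC)CC
Why: routine silylation of the primary alcohol, with TES chosen because it can later be removed in the presence of TBS ethers.

Step 3
Reactants: 3 triethylsilyl ether of 2
Product: 4 (4S,5R)-4,5-epoxy-4-methyl-6-(triethylsilyloxy)hexanal
Conditions: O3, CH2Cl2, −78 °C; then PPh3
Reagents that add atoms: ozone [O-][O+]=O
Why: ozonolysis with reductive work-up cleaves the only remaining alkene to the C1 aldehyde without touching the epoxide or silyl ether.

Step 4
Reactants: 4 (4S,5R)-4,5-epoxy-4-methyl-6-(triethylsilyloxy)hexanal; 5 2-bromoprop-2-en-1-ol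
Product: 6 (6S,7R)-6,7-epoxy-6-methyl-2-methylidene-8-(triethylsilyloxy)octane-1,3-diol (both C3 epimers)
Conditions: CrCl2 (6 equiv), NiCl2 (2 mol%), DMF, rt
Reagents that add atoms: none
Why: Nozaki–Hiyama–Kishi addition of the alkenylchromium reagent to the aldehyde is chemoselective for CHO in the presence of the epoxide, and the new carbinol (C1) may form as both epimers because it is oxidised in step 13.

Step 5
Reactants: 7 di-tert-butyl L-tartrate
Product: 8 tert-butyl glyoxylate
Conditions: H5IO6, Et2O, rt
Reagents that add atoms: none
Why: periodate glycol cleavage of the tartrate diol gives two equivalents of the glyoxylate.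

Step 6
Reactants: 8 tert-butyl glyoxylate; 9 methyl propiolate
Product: 10 1-tert-butyl 5-methyl 2-hydroxypent-3-ynedioate (racemic)
Conditions: 9, LiHMDS, THF, −78 °C; then 8; AcOH quench at −78 °C
Reagents that add atoms: none
Why: 1,2-addition of lithium methyl propiolate to the aldehyde forms the C7–C8 bond, and the racemic carbinol (C8) is acceptable because this centre is reset in step 14.

Step 7
Reactants: 10 1-tert-butyl 5-methyl 2-hydroxypent-3-ynedioate
Product: 11 1-tert-butyl 5-methyl (3Z)-2-hydroxy-4-(hydroxymethyl)-3-iodopent-3-enedioate (racemic; iodine cis to CO2Me)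
Conditions: MgI2 (1.5 equiv), monomeric CH2O (from cracked paraformaldehyde), CH2Cl2, −20 → 0 °C
Reagents that add atoms: magnesium iodide [Mg+2].[I-].[I-]; formaldehyde C=O
Why: β-iodo Morita–Baylis–Hillman-type three-component reaction, in which iodide adds to the ynoate carbon β to CO2Me and the magnesium allenolate is hydroxymethylated at the α-carbon, the anti addition placing iodine cis to the methyl ester.

Step 8
Reactants: 11 1-tert-butyl 5-methyl (3Z)-2-hydroxy-4-(hydroxymethyl)-3-iodopent-3-enedioate
Product: 13 (3Z)-2-(tert-butyldimethylsilyloxy)-4-[(tert-butyldimethylsilyloxy)methyl]-3-iodo-5-methoxy-5-oxopent-3-enoic acid (racemic), via tris-silyl ester 12 (not isolated)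
Conditions: TBSOTf (3.5 equiv), 2,6-lutidine, CH2Cl2, 0 °C → rt; then THF/H2O/AcOH, rt
Reagents that add atoms: tert-butyldimethylsilyl triflate CC(C)(C)[Si](C)(C)OS(=O)(=O)C(F)(F)F
Why: the silyl triflate silylates both hydroxyls and converts the tert-butyl ester into a labile silyl ester, which mild aqueous acid hydrolyses to the free acid while the two TBS ethers stay.

Step 9
Reactants: 6 diol; 13 acid
Product: 14 ester of acid 13 with the primary allylic hydroxyl (C14–OH) of 6 (C1 and C8 epimers)
Conditions: EDC·HCl (1.2 equiv), DMAP (10 mol%), CH2Cl2, −20 → 0 °C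
Reagents that add atoms: none
Why: Steglich esterification acylates the unhindered primary allylic alcohol in preference to the secondary one, and the diastereomer mixture is harmless because C1 and C8 are both erased later.

Step 10
Reactants: 14 ester
Product: 15 primary alcohol (14 without the triethylsilyl group)
Conditions: HF·pyridine, pyridine, THF, 0 °C
Reagents that add atoms: none
Why: buffered HF·pyridine should cleave the primary TES ether much faster than the primary and secondary TBS ethers and should spare the epoxide.

Step 11
Reactants: 15 primary alcohol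
Product: 16 α,β-epoxy aldehyde (C6 aldehyde; C1–OH retained)
Conditions: TEMPO (10 mol%), PhI(OAc)2 (1.1 equiv), CH2Cl2, 0 °C → rt
Reagents that add atoms: none
Why: oxoammonium oxidation is selective for the primary alcohol over the secondary allylic alcohol, and any over-oxidation at C1 would only anticipate step 13.

Step 12
Reactants: 16 α,β-epoxy aldehyde
Product: 18 12-membered hydroxy macrolactone with fused butenolide (4S,5R,6R; C1 and C8 epimers), via hydroxy ester 17 (not isolated)
Conditions: CrCl2 (8 equiv, no nickel), DMSO/THF, rt, slow addition to 2 mM; aqueous work-up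
Reagents that add atoms: none
Why: intramolecular Nozaki–Hiyama–Kishi reaction of the activated β-iodo enoate forms C6–C7 and closes the 12-membered ring, the chromium alkoxide then lactonises onto the cis methyl ester to give the butenolide, and C6 is set by Felkin–Anh/Cornforth addition anti to the epoxide C–O bond, which gives the erythro (6R) epoxy carbinol.

Step 13
Reactants: 18 12-membered hydroxy macrolactone
Product: 19 12-membered keto macrolactone (C1 ketone; 2-acylallyl ester; C8 epimers)
Conditions: Dess–Martin periodinane, NaHCO3, CH2Cl2, 0 °C → rt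
Reagents that add atoms: none
Why: oxidation of the secondary allylic alcohol gives the α-methylene ketone, which turns the lactone O–CH2 into a Baylis–Hillman-type allylic ester and merges the C1 epimers.

Step 14
Reactants: 19 12-membered keto macrolactone
Product: 21 10-membered carbocycle as its 8,13-bis(tert-butyldimethylsilyl) ether (4S,5R,6R,8R), via palladium dienolate 20 (not isolated)
Conditions: Pd2(dba)3·CHCl3 (5 mol%), N,N′-(trans-cyclohexane-1,2-diyl)bis[2-(diphenylphosphanyl)benzamide] (12 mol%, enantiomer chosen for the 8R configuration of 21), degassed 1,4-dioxane, 2 mM, 40 → 60 °C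
Reagents that add atoms: none
Why: Proposed new method: Pd(0) ionises the C14–O bond of the 2-acylallyl ester, the tethered carboxylate on the doubly activated C8 (α-silyloxy, vinylogous to the butenolide carbonyl) loses CO2, and the dienolate/π-allylpalladium pair 20 collapses by C–C bond formation between C8 and a CH2 terminus of the allyl unit (both termini give the same product), so the 12-membered lactone is excised of its C(=O)–O unit and re-closed as the 10-membered carbocycle with the exocyclic methylene on C10. The closest known reaction type is the Tsuji–Trost decarboxylative allylation of allyl esters of stabilised carboxylic acids, including its vinylogous variant in which an unsaturated lactone (allyl coumarin-3-carboxylates) is allylated at the γ-carbon; new here is the macrocyclic, ring-contracting use with a butenolide dienolate. The ring closes by outer-sphere attack of the dienolate γ-carbon on the π-allyl ligand, a 10-membered closure held together by the C1–C7 tether. C8 is the only new stereocentre: both C8 epimers of 19 converge on the same planar dienolate, and the alkylated face is to be set by the chiral bis(phosphine) ligand together with the resident C6 centre; the sense cannot be predicted with confidence, so it is to be established on the first run. The step needs γ- rather than α-attack (C11 is fully substituted, and an α-adduct is a 1,5-diene that can reach the same product by Cope rearrangement on warming), collapse faster than proton transfer, and no β-elimination at C13, which is why C13 carries a silyl ether and not the acetate at this stage.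

Step 15
Reactants: 21 10-membered bis-silyl ether
Product: 22 8,13-diol
Conditions: HF·pyridine, pyridine, THF, 0 °C → rt
Reagents that add atoms: none
Why: buffered acidic fluoride removes both TBS ethers under conditions that should spare the epoxide, enone and butenolide and should not promote lactone migration to O8.

Step 16
Reactants: 22 8,13-diol
Product: 24 target CNP0266914.1, via monoacetate 23 (not isolated)
Conditions: AcCl (1.05 equiv), 2,4,6-collidine, CH2Cl2, −78 °C; then methacrylic anhydride, DMAP (20 mol%), −78 → 0 °C
Reagents that add atoms: acetyl chloride CC(=O)Cl; methacrylic anhydride CC(=C)C(=O)OC(=O)C(C)=C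
Why: the primary allylic hydroxyl is acetylated selectively at low temperature and the remaining secondary C8 hydroxyl is then acylated with retention, under weakly basic conditions that avoid elimination of the C13 acetate.

**Compound list**
1 | nerol, (2Z)-3,7-dimethylocta-2,6-dien-1-ol | CC(C)=CCC/C(C)=C\CO | starting material
2 | (2R,3S)-2,3-epoxynerol | CC(C)=CCC[C@]1(C)O[C@@H]1CO | intermediate
3 | triethylsilyl ether of 2 | CC(C)=CCC[C@]1(C)O[C@@H]1CO[Si](CC)(CC)CC | intermediate
4 | (4S,5R)-4,5-epoxy-4-methyl-6-(triethylsilyloxy)hexanal | O=CCC[C@]1(C)O[C@@H]1CO[Si](CC)(CC)CC | intermediate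
5 | 2-bromoprop-2-en-1-ol | OCC(Br)=C | starting material
6 | (6S,7R)-6,7-epoxy-6-methyl-2-methylidene-8-(triethylsilyloxy)octane-1,3-diol, C3 epimers | C=C(CO)C(O)CC[C@]1(C)O[C@@H]1CO[Si](CC)(CC)CC | intermediate
7 | di-tert-butyl L-tartrate | CC(C)(C)OC(=O)[C@H](O)[C@@H](O)C(=O)OC(C)(C)C | starting material
8 | tert-butyl glyoxylate | CC(C)(C)OC(=O)C=O | intermediate
9 | methyl propiolate | C#CC(=O)OC | starting material
10 | 1-tert-butyl 5-methyl 2-hydroxypent-3-ynedioate, racemic | COC(=O)C#CC(O)C(=O)OC(C)(C)C | intermediate
11 | 1-tert-butyl 5-methyl (3Z)-2-hydroxy-4-(hydroxymethyl)-3-iodopent-3-enedioate, racemic | CC(C)(C)OC(=O)C(O)/C(I)=C(\CO)C(=O)OC | intermediate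
12 | tert-butyldimethylsilyl ester of 13 (tris-silyl compound) | CC(C)(C)[Si](C)(C)OC(=O)C(O[Si](C)(C)C(C)(C)C)/C(I)=C(\CO[Si](C)(C)C(C)(C)C)C(=O)OC | intermediate (not isolated)
13 | (3Z)-2-(TBS-oxy)-4-[(TBS-oxy)methyl]-3-iodo-5-methoxy-5-oxopent-3-enoic acid, racemic | OC(=O)C(O[Si](C)(C)C(C)(C)C)/C(I)=C(\CO[Si](C)(C)C(C)(C)C)C(=O)OC | intermediate
14 | ester of 13 with the primary allylic OH of 6 | C=C(COC(=O)C(O[Si](C)(C)C(C)(C)C)/C(I)=C(\CO[Si](C)(C)C(C)(C)C)C(=O)OC)C(O)CC[C@]1(C)O[C@@H]1CO[Si](CC)(CC)CC | intermediate
15 | 14 with free primary epoxy alcohol (TES removed) | C=C(COC(=O)C(O[Si](C)(C)C(C)(C)C)/C(I)=C(\CO[Si](C)(C)C(C)(C)C)C(=O)OC)C(O)CC[C@]1(C)O[C@@H]1CO | intermediate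
16 | α,β-epoxy aldehyde from 15 | C=C(COC(=O)C(O[Si](C)(C)C(C)(C)C)/C(I)=C(\CO[Si](C)(C)C(C)(C)C)C(=O)OC)C(O)CC[C@]1(C)O[C@@H]1C=O | intermediate
17 | 12-membered ring hydroxy ester (C6–C7 formed, CO2Me cis to C6) | OC1CC[C@]2(C)O[C@@H]2[C@H](O)/C(=C(/CO[Si](C)(C)C(C)(C)C)C(=O)OC)C(O[Si](C)(C)C(C)(C)C)C(=O)OCC1=C | intermediate (not isolated)
18 | 12-membered hydroxy macrolactone with fused butenolide (4S,5R,6R) | OC1CC[C@]2(C)O[C@@H]2[C@@H]2OC(=O)C(CO[Si](C)(C)C(C)(C)C)=C2C(O[Si](C)(C)C(C)(C)C)C(=O)OCC1=C | intermediate
19 | 12-membered keto macrolactone (C1 ketone, 2-acylallyl ester) | O=C1CC[C@]2(C)O[C@@H]2[C@@H]2OC(=O)C(CO[Si](C)(C)C(C)(C)C)=C2C(O[Si](C)(C)C(C)(C)C)C(=O)OCC1=C | intermediate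
20 | palladium dienolate ion pair after loss of CO2 (drawn as σ-allyl, ligands omitted) | C=C(C[Pd+])C(=O)CC[C@]1(C)O[C@@H]1[C@@H]1OC([O-])=C(CO[Si](C)(C)C(C)(C)C)C1=CO[Si](C)(C)C(C)(C)C | intermediate (not isolated)
21 | 10-membered carbocycle, 8,13-bis(TBS) ether (4S,5R,6R,8R) | CC(C)(C)[Si](C)(C)O[C@@H]1CC(=C)C(=O)CC[C@]2(C)O[C@@H]2[C@@H]2OC(=O)C(CO[Si](C)(C)C(C)(C)C)=C21 | intermediate
22 | 8,13-diol | O[C@@H]1CC(=C)C(=O)CC[C@]2(C)O[C@@H]2[C@@H]2OC(=O)C(CO)=C21 | intermediate
23 | 13-acetate 8-ol | O[C@@H]1CC(=C)C(=O)CC[C@]2(C)O[C@@H]2[C@@H]2OC(=O)C(COC(C)=O)=C21 | intermediate (not isolated)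
24 | CNP0266914.1 | C=C(C)C(=O)O[C@@H]1CC(=C)C(=O)CC[C@]2(C)O[C@@H]2[C@@H]2OC(=O)C(COC(C)=O)=C21 | target

**Step count:** 16 steps in total. Longest linear sequence: 12 steps (steps 1–4 then 9–16, or steps 5–8 then 9–16).

**Steps most likely to fail**

Step 14 (Proposed new method). What may go wrong: C-allylation at the α-carbon C11 or O-allylation instead of bond formation at C8; poor facial selectivity at C8, which is the least predictable point of the route; proton transfer to the dienolate; loss of silyloxide from C13. The fallback uses known chemistry, sets out from 19 and comes back at 21. Ireland–Claisen ring contraction of the macrolactone (LiHMDS 1.05 equiv, Me3SiCl, THF, −78 °C → rt) removes C8–H, the most acidic proton of 19, and the silyl ketene acetal rearranges across the allyl ester whose alkene is exocyclic; this forms C8–C9, contracts the ring from 12 to 10 members and gives after work-up the C8-quaternary carboxylic acid F1. Heating F1 in pyridine (Doebner-type decarboxylation of a vinylogous malonic acid) should give 21 together with its C8 epimer, to be separated.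

Step 12. What may go wrong: intermolecular coupling outrunning the 12-membered ring closure; erosion of the Felkin preference at C6 inside the macrocyclic transition state; simple reduction of the iodo enoate. The fallback sets out from 13, 5 and 2 and comes back at 18; it makes the butenolide intermolecularly and closes the ring at C1–C10 instead. Acid 13 is esterified with 5 (EDC, DMAP) to the 2-bromoallyl ester F2, and 2 is oxidised (Dess–Martin) to (2S,3S)-2,3-epoxyneral F3. Nickel-free CrCl2 couples F2 with F3 (the unactivated vinyl bromide stays intact) and lactonisation gives the open-chain butenolide F4 under acyclic Felkin control. Ozonolysis of the trisubstituted alkene of F4 gives the aldehyde F5, and Ni/Cr-mediated intramolecular coupling of its vinyl bromide with the aldehyde closes the 12-membered ring to 18.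

Step 7. What may go wrong: slow iodide addition to the internal, γ-oxygenated ynoate; oligomerisation of formaldehyde before the aldol; E/Z erosion of the iodoalkene. The fallback sets out from 10 and comes back at 13; it replaces the one-pot three-component reaction on the free alcohol by a stepwise sequence on the protected ynoate. Compound 10 is silylated (TBSCl, imidazole) to the silyl ether F6; Et2AlI (CH2Cl2, 0 °C) pre-forms the β-iodo aluminium allenolate, which is hydroxymethylated with monomeric formaldehyde at −78 °C to the (Z)-iodo alcohol F7; the conditions of step 8 then convert F7 into 13.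

**Further compounds**
F1 | step 14 | 10-membered C8-quaternary carboxylic acid from Ireland–Claisen ring contraction of 19 | CC(C)(C)[Si](C)(C)OC1(C(=O)O)CC(=C)C(=O)CC[C@]2(C)O[C@@H]2[C@@H]2OC(=O)C(CO[Si](C)(C)C(C)(C)C)=C21
F2 | step 12 | 2-bromoallyl ester of acid 13 | C=C(Br)COC(=O)C(O[Si](C)(C)C(C)(C)C)/C(I)=C(\CO[Si](C)(C)C(C)(C)C)C(=O)OC
F3 | step 12 | (2S,3S)-2,3-epoxyneral | CC(C)=CCC[C@]1(C)O[C@@H]1C=O
F4 | step 12 | open-chain butenolide from F2 and F3 (4S,5R,6R) | CC(C)=CCC[C@]1(C)O[C@@H]1[C@@H]1OC(=O)C(CO[Si](C)(C)C(C)(C)C)=C1C(O[Si](C)(C)C(C)(C)C)C(=O)OCC(Br)=C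
F5 | step 12 | aldehyde from ozonolysis of F4 | O=CCC[C@]1(C)O[C@@H]1[C@@H]1OC(=O)C(CO[Si](C)(C)C(C)(C)C)=C1C(O[Si](C)(C)C(C)(C)C)C(=O)OCC(Br)=C
F6 | step 7 | tert-butyldimethylsilyl ether of 10 | COC(=O)C#CC(O[Si](C)(C)C(C)(C)C)C(=O)OC(C)(C)C
F7 | step 7 | 1-tert-butyl 5-methyl (3Z)-2-(TBS-oxy)-4-(hydroxymethyl)-3-iodopent-3-enedioate | CC(C)(C)OC(=O)C(O[Si](C)(C)C(C)(C)C)/C(I)=C(\CO)C(=O)OC
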